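**Strategy.** The target is 7-epi-clusianone: a bicyclo[3.3.1]nonane-2,4,9-trione (bridgeheads C1 and C5, gem-dimethyl C8 next to C1, bridging ketone C9) whose C7 prenyl group is endo. Everything rests on reading ring C1–C2–C3–C4–C5–C9 as a dearomatised 2-benzoylphloroglucinol in which the prenyl-bearing carbons C1 and C5 form a 1,3-dinucleophile. One operation joins the achiral diprenylated benzoylphloroglucinol to an α-(acetoxymethyl)-β,β-dimethyl enal, makes C1–C8 and C5–C6, closes ring C1–C8–C7–C6–C5–C9 and sets C1, C5 and C7 under chiral phase-transfer control. The endo formyl group is then turned into the third prenyl group by vinyl addition, allylic hydrogenolysis and cross-metathesis.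

Key step: step 5

Assumption 1 (catalyst sense): which pseudo-enantiomeric cinchona salt leads to the (1S,5R,7S) series cannot be predicted with confidence; the route is written for the hydrocinchonidinium salt, and its hydrocinchoninium analogue takes its place, with nothing else changed, if the first run gives the antipode.

Assumption 2 (ring–chain tautomerism): the 7-endo aldehyde made in the key step can close reversibly onto its own enolic C3 (internal aldol); the closed form is treated as a resting tautomer of that aldehyde, because the base of the following step reopens it.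

Stereodescriptors refer to the numbering above and to the tautomer drawn in the SMILES.

**Step 1**
Reactants: 1 2,4,6-trihydroxybenzophenone; 2 prenyl bromide (1-bromo-3-methylbut-2-ene)
Product: 3 2,4,6-trihydroxy-3,5-bis(3-methylbut-2-enyl)benzophenone
Conditions: 2 (2.1 equiv), 10% aq. KOH, 0 °C → rt
Reagents that add atoms: none
Why: Base-mediated C-alkylation of a phloroglucinol polyanion in water, where hydrogen bonding to the phenoxide oxygens steers the ambident anion to its two free ring carbons, and limiting the bromide to two equivalents holds back geminal over-alkylation.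

**Step 2**
Reactants: 4 dimethyl isopropylidenemalonate
Product: 5 2-(propan-2-ylidene)propane-1,3-diol
Conditions: i-Bu2AlH (DIBAL-H, 4.5 equiv), CH2Cl2, −78 → 0 °C; aq. potassium sodium tartrate
Reagents that add atoms: none
Why: Ester-to-alcohol reduction with an electrophilic aluminium hydride, which reduces both esters by 1,2-addition and leaves the hindered tetrasubstituted alkene untouched.

**Step 3**
Reactants: 5 2-(propan-2-ylidene)propane-1,3-diol
Product: 7 2-(hydroxymethyl)-3-methylbut-2-enyl acetate, via cyclic orthoester 6 (not isolated)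
Conditions: MeC(OMe)3 (1.2 equiv), PPTS (cat.), CH2Cl2, rt; then H2O, rt
Reagents that add atoms: trimethyl orthoacetate, CC(OC)(OC)OC; water, O
Why: Monoacetylation of a symmetrical 1,3-diol through its cyclic orthoester, whose mild acid hydrolysis opens the dioxanylium ion to exactly one acetate and one free hydroxyl, so that no diacetate can form.

**Step 4**
Reactants: 7 2-(hydroxymethyl)-3-methylbut-2-enyl acetate
Product: 8 2-(acetoxymethyl)-3-methylbut-2-enal
Conditions: activated MnO2 (excess), CH2Cl2, rt
Reagents that add atoms: none
Why: MnO2 oxidation of an allylic alcohol, which spares the acetate and raises no question of alkene geometry because the β-carbon carries two methyl groups.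

**Step 5 (key step)**
Reactants: 3 2,4,6-trihydroxy-3,5-bis(3-methylbut-2-enyl)benzophenone; 8 2-(acetoxymethyl)-3-methylbut-2-enal
Product: 10 (1S,5R,7S)-7-endo-formyl-3-[hydroxy(phenyl)methylidene]-8,8-dimethyl-1,5-bis(3-methylbut-2-enyl)bicyclo[3.3.1]nonane-2,4,9-trione, via acrolein-bearing dienone 9 (not isolated)
Conditions: 8 (1.5 equiv), CsOH·H2O (5 equiv), 2,7-bis[(O(9)-allylhydrocinchonidinium-N-yl)methyl]naphthalene dibromide (25 mol %), 4 Å molecular sieves, CH2Cl2, −50 °C; cold pH 5 buffer
Reagents that add atoms: none
Why: The cesium phenoxide of 3, ion-paired with the chiral ammonium cation, attacks the CMe2 terminus of 8 through one prenyl-bearing carbon, the enolate formed expels acetate (E1cB) to give the 2-substituted acrolein 9 (C1–C8 made), the second prenyl-bearing carbon then adds to the new methylene (C5–C6) and the aldehyde enolate is protonated at C7. This is the known alkylative dearomatization–annulation of acylphloroglucinols with α-(acetoxymethyl) Michael acceptors, run in its chiral phase-transfer form. The one ring closed, C1–C8–C7–C6–C5–C9, forms by a 6-endo-trig intramolecular Michael addition through a chair-like transition state. C1 is set by the catalyst, which must tell apart the two enantiotopic faces of each prenylated carbon of the mirror-symmetric phenoxide; C5 follows from C1 because the three-atom tether reaches only the ring face it already occupies; C7 is set by protonation of the enolate from the exo face, the endo face being covered by the C2–C3–C4 bridge, so the formyl group ends endo. The step needs C- over O-alkylation and closure through C5 and not through the benzoyl-bearing carbon: O-adducts revert by retro-oxa-Michael, the acylated carbon is the most stabilised and least nucleophilic site, and once both bonds are made the bridged trione cannot rearomatize. The low temperature and the cold buffered quench should keep the kinetic 7-endo aldehyde from equilibrating to the 7-exo epimer, and only the endo epimer can rest as the internal C3 aldol form, which step 6 reopens.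

**Step 6**
Reactants: 10 the 7-endo-formyl trione
Product: 11 7-endo-(1-hydroxyprop-2-enyl)-3-[hydroxy(phenyl)methylidene]-8,8-dimethyl-1,5-bis(3-methylbut-2-enyl)bicyclo[3.3.1]nonane-2,4,9-trione (C1, C5, C7 as in 10; carbinol carbon as a mixture of epimers)
Conditions: CH2=CHMgBr (4 equiv), CeCl3 (anhydrous, 4 equiv), THF, −78 → −20 °C; pH 7 buffer
Reagents that add atoms: vinylmagnesium bromide, C=C[Mg]Br
Why: Organocerium 1,2-addition to an aldehyde, in which the first equivalent turns the β-triketone into its unreactive metal enolate (and reopens any internally closed aldol form by retro-aldol) and the weakly basic vinylcerium then adds to the formyl group faster than it deprotonates C7, which thereby stops being epimerizable; the new carbinol centre is not controlled and is erased in step 9.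

**Step 7**
Reactants: 11 the allylic alcohol with free enol
Product: 12 3-benzoyl-7-endo-(1-hydroxyprop-2-enyl)-4-methoxy-8,8-dimethyl-1,5-bis(3-methylbut-2-enyl)bicyclo[3.3.1]non-3-ene-2,9-dione (C1, C5, C7 as in 10)
Conditions: TMSCHN2 (2 M in hexanes, 1.5 equiv), i-Pr2NEt, MeCN–MeOH (9:1), 0 °C
Reagents that add atoms: (trimethylsilyl)diazomethane, C[Si](C)(C)C=[N+]=[N-]
Why: O-methylation of an acidic enol (a vinylogous carboxylic acid) by a diazoalkane, which ignores the secondary alcohol and should take the less hindered oxygen at C4, remote from the C8 methyl groups; a C2–O regioisomer, should any form, converges in step 11.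

**Step 8**
Reactants: 12 the 4-O-methyl allylic alcohol
Product: 13 methyl carbonate of 12 (3-benzoyl-4-methoxy-7-endo-[1-(methoxycarbonyloxy)prop-2-enyl]-8,8-dimethyl-1,5-bis(3-methylbut-2-enyl)bicyclo[3.3.1]non-3-ene-2,9-dione)
Conditions: ClCO2Me (3 equiv), pyridine, DMAP (cat.), CH2Cl2, 0 °C → rt
Reagents that add atoms: methyl chloroformate, COC(=O)Cl
Why: Amine-catalysed acylation of a secondary alcohol to a mixed carbonate, under conditions in which no alkoxide forms that could attack the neighbouring vinylogous ester.

**Step 9**
Reactants: 13 the allylic methyl carbonate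
Product: 14 7-endo-allyl-3-benzoyl-4-methoxy-8,8-dimethyl-1,5-bis(3-methylbut-2-enyl)bicyclo[3.3.1]non-3-ene-2,9-dione
Conditions: Pd(OAc)2 (5 mol %), n-Bu3P (10 mol %), HCO2H–Et3N (3 equiv each), THF, 40 °C
Reagents that add atoms: none
Why: Tsuji formate hydrogenolysis of an allylic carbonate, in which zerovalent palladium ionises the carbonate, the bound formate loses CO2 and the resulting hydride is delivered to the more substituted allyl terminus (the carbon on C7) to give the terminal olefin; C7 lies outside the allyl system and keeps its configuration, and the methyl enol ether keeps C3 from acting as a nucleophile.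

**Step 10**
Reactants: 14 the 7-endo-allyl compound
Product: 15 4-O-methyl-7-epi-clusianone (3-benzoyl-4-methoxy-8,8-dimethyl-1,5,7-tris(3-methylbut-2-enyl)bicyclo[3.3.1]non-3-ene-2,9-dione, 7-endo)
Conditions: 2-methyl-2-butene (large excess), second-generation Grubbs catalyst RuCl2(=CHPh)(H2IMes)(PCy3) (10 mol %), CH2Cl2, 40 °C
Reagents that add atoms: 2-methyl-2-butene, CC=C(C)C
Why: Olefin cross-metathesis of a terminal alkene with 2-methyl-2-butene, which caps it as the trisubstituted prenyl terminus while exchange at the two existing prenyl groups is degenerate.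

**Step 11**
Reactants: 15 4-O-methyl-7-epi-clusianone
Product: 16 7-epi-clusianone, (1S,5R,7S)-3-[hydroxy(phenyl)methylidene]-8,8-dimethyl-1,5,7-tris(3-methylbut-2-enyl)bicyclo[3.3.1]nonane-2,4,9-trione (7-endo)
Conditions: LiCl (10 equiv), DMSO, 120 °C; cold dilute aq. HCl to pH 4
Reagents that add atoms: none
Why: Krapcho-type O-demethylation, in which chloride attacks the methyl carbon of the vinylogous ester (SN2) and releases the stabilised triketone enolate; C1 and C5 are quaternary and C7 is not α to a carbonyl, so no stereocentre is at risk.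

**Compound list**
1 | 2,4,6-trihydroxybenzophenone | O=C(c1ccccc1)c1c(O)cc(O)cc1O | starting material
2 | prenyl bromide | CC(C)=CCBr | starting material
3 | 2,4,6-trihydroxy-3,5-bis(3-methylbut-2-enyl)benzophenone | O=C(c1ccccc1)c1c(O)c(CC=C(C)C)c(O)c(CC=C(C)C)c1O | intermediate
4 | dimethyl isopropylidenemalonate | COC(=O)C(=C(C)C)C(=O)OC | starting material
5 | 2-(propan-2-ylidene)propane-1,3-diol | CC(C)=C(CO)CO | intermediate
6 | 2-methoxy-2-methyl-5-(propan-2-ylidene)-1,3-dioxane | COC1(C)OCC(=C(C)C)CO1 | intermediate (not isolated)
7 | 2-(hydroxymethyl)-3-methylbut-2-enyl acetate | CC(=O)OCC(CO)=C(C)C | intermediate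
8 | 2-(acetoxymethyl)-3-methylbut-2-enal | CC(=O)OCC(C=O)=C(C)C | intermediate
9 | 2-benzoyl-6-(3-formyl-2-methylbut-3-en-2-yl)-3,5-dihydroxy-4,6-bis(3-methylbut-2-enyl)cyclohexa-2,4-dien-1-one (the quaternary ring carbon becomes C1) | C=C(C=O)C(C)(C)[C@]1(CC=C(C)C)C(=O)C(C(=O)c2ccccc2)=C(O)C(CC=C(C)C)=C1O | intermediate (not isolated)
10 | (1S,5R,7S)-7-endo-formyl-3-[hydroxy(phenyl)methylidene]-8,8-dimethyl-1,5-bis(3-methylbut-2-enyl)bicyclo[3.3.1]nonane-2,4,9-trione | O=C[C@H]1C[C@@]2(CC=C(C)C)C(=O)/C(=C(/O)c3ccccc3)C(=O)[C@](CC=C(C)C)(C2=O)C1(C)C | intermediate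
11 | 7-endo-(1-hydroxyprop-2-enyl) analogue of 10, carbinol epimers | C=CC(O)[C@H]1C[C@@]2(CC=C(C)C)C(=O)/C(=C(/O)c3ccccc3)C(=O)[C@](CC=C(C)C)(C2=O)C1(C)C | intermediate
12 | 3-benzoyl-7-endo-(1-hydroxyprop-2-enyl)-4-methoxy-8,8-dimethyl-1,5-bis(3-methylbut-2-enyl)bicyclo[3.3.1]non-3-ene-2,9-dione | C=CC(O)[C@H]1C[C@@]2(CC=C(C)C)C(OC)=C(C(=O)c3ccccc3)C(=O)[C@](CC=C(C)C)(C2=O)C1(C)C | intermediate
13 | methyl carbonate of 12 | C=CC(OC(=O)OC)[C@H]1C[C@@]2(CC=C(C)C)C(OC)=C(C(=O)c3ccccc3)C(=O)[C@](CC=C(C)C)(C2=O)C1(C)C | intermediate
14 | 7-endo-allyl-3-benzoyl-4-methoxy-8,8-dimethyl-1,5-bis(3-methylbut-2-enyl)bicyclo[3.3.1]non-3-ene-2,9-dione | C=CC[C@H]1C[C@@]2(CC=C(C)C)C(OC)=C(C(=O)c3ccccc3)C(=O)[C@](CC=C(C)C)(C2=O)C1(C)C | intermediate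
15 | 4-O-methyl-7-epi-clusianone | CC(C)=CC[C@H]1C[C@@]2(CC=C(C)C)C(OC)=C(C(=O)c3ccccc3)C(=O)[C@](CC=C(C)C)(C2=O)C1(C)C | intermediate
16 | 7-epi-clusianone (1S,5R,7S; 7-endo prenyl) | CC(C)=CC[C@H]1C[C@@]2(CC=C(C)C)C(=O)/C(=C(/O)c3ccccc3)C(=O)[C@](CC=C(C)C)(C2=O)C1(C)C | target

**Step count.** Total: 11 steps. Longest linear sequence: 10 steps (4 → 16, steps 2–11); the arene branch (step 1) joins at step 5.

**Steps most likely to fail**

Step 5. What may go wrong: the chiral ion pair may discriminate poorly between the two enantiotopic faces of each prenylated carbon, so that the first C–C bond forms with low enantioselectivity. Fallback (resolution in place of asymmetric catalysis): setting out from 3 and 8, the annulation is run under the same cold conditions with the achiral salt n-Bu4NBr. This should give 10 together with its mirror image, the (1R,5S,7R)-aldehyde F1. The antipodes are separated by preparative supercritical-fluid chromatography on an amylose tris(3,5-dimethylphenylcarbamate) phase, and enantiopure 10 comes back to the route at step 6.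

Step 6. What may go wrong: deprotonation at C7 by the basic vinyl reagent before addition, which would erode the endo configuration, or competing addition to the C9 ketone. Fallback (protection first, then a non-basic organochromium addition): setting out from 10, the enol is methylated first (TMSCHN2, i-Pr2NEt, MeCN–MeOH, 0 °C) to the 4-O-methyl enol ether aldehyde F2. The vinyl group is then introduced by a Nozaki–Hiyama–Kishi reaction (vinyl bromide, CrCl2, NiCl2 (cat.), DMF, rt), whose vinylchromium species is not basic and adds to aldehydes only. This gives 12, where the route is rejoined.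

Step 9. What may go wrong: hydride delivery to the unsubstituted allyl terminus, β-hydride loss from the π-allyl complex toward C7, or capture of the endo-held allyl cation by ring C1–C2–C3–C4–C5–C9. Fallback (transposition followed by a sigmatropic reduction, with no π-allylpalladium cation): setting out from 12, acetylation (Ac2O, pyridine, DMAP) gives the secondary allylic acetate F3. PdCl2(MeCN)2 (cat.) in THF moves the acetate by [3,3] transposition to the primary (E)-allylic acetate F4. K2CO3 in MeOH frees the primary (E)-allylic alcohol F5. A Myers reductive transposition (2-nitrobenzenesulfonylhydrazide, PPh3, diethyl azodicarboxylate, THF, −30 °C → rt) then passes through the N-allyl sulfonylhydrazide F6 and the allylic diazene F7. The diazene loses N2 by a retro-ene shift that places the hydrogen on the carbon attached to C7 and gives 14, where the route is rejoined.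

**Further compounds**
F1 | step 5 | (1R,5S,7R)-enantiomer of aldehyde 10 | O=C[C@@H]1C[C@]2(CC=C(C)C)C(=O)/C(=C(/O)c3ccccc3)C(=O)[C@@](CC=C(C)C)(C2=O)C1(C)C
F2 | step 6 | 3-benzoyl-7-endo-formyl-4-methoxy-8,8-dimethyl-1,5-bis(3-methylbut-2-enyl)bicyclo[3.3.1]non-3-ene-2,9-dione | O=C[C@H]1C[C@@]2(CC=C(C)C)C(OC)=C(C(=O)c3ccccc3)C(=O)[C@](CC=C(C)C)(C2=O)C1(C)C
F3 | step 9 | acetate of 12 (secondary allylic acetate) | C=CC(OC(C)=O)[C@H]1C[C@@]2(CC=C(C)C)C(OC)=C(C(=O)c3ccccc3)C(=O)[C@](CC=C(C)C)(C2=O)C1(C)C
F4 | step 9 | 7-endo-[(E)-3-acetoxyprop-1-enyl] analogue of 14 | CC(=O)OC/C=C/[C@H]1C[C@@]2(CC=C(C)C)C(OC)=C(C(=O)c3ccccc3)C(=O)[C@](CC=C(C)C)(C2=O)C1(C)C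
F5 | step 9 | 7-endo-[(E)-3-hydroxyprop-1-enyl] analogue of 14 | OC/C=C/[C@H]1C[C@@]2(CC=C(C)C)C(OC)=C(C(=O)c3ccccc3)C(=O)[C@](CC=C(C)C)(C2=O)C1(C)C
F6 | step 9 | N-allyl-N-(2-nitrobenzenesulfonyl)hydrazine derived from F5 | NN(C/C=C/[C@H]1C[C@@]2(CC=C(C)C)C(OC)=C(C(=O)c3ccccc3)C(=O)[C@](CC=C(C)C)(C2=O)C1(C)C)S(=O)(=O)c1ccccc1[N+](=O)[O-]
F7 | step 9 | allylic diazene derived from F6 | N=NC/C=C/[C@H]1C[C@@]2(CC=C(C)C)C(OC)=C(C(=O)c3ccccc3)C(=O)[C@](CC=C(C)C)(C2=O)C1(C)C
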